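**Plan**
- Ring C is cut at O1–C2 (cyclodehydration) and at C3–C4 (crossed Claisen), which gives a ring A benzoate and a ring B α-methoxy ketone. The ketone is cut at C2–C1' (aryllithium plus Weinreb amide) and at the prenyl ether O–C bond.
- Ring A is cut at C4a–C8a, back to a 4-alkoxy-2-pyrone with a CH(OMe)CO2Me side chain at its C6. This comes from triacetic acid lactone by carboxylation of the methyl group and carbenoid O–H insertion into methanol.
- Feature used: ring A carries the acetate-type oxygens at C5, C7 and C8a, and C4a–C8a is its polyketide ring-closing bond. In the pyrone the C5 oxygen is a masked enol ether, so after closure the only free hydroxyl beside C4a is the one at C8a, next to the C8 methoxy group.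
- Forward order: pyrone side chain, ring A (step 5), silylation, ring B ketone joined through C3–C4, ring C closed through O1–C2, acetal removed.
- Stereochemistry: the target has no stereocenter and its prenyl alkene has no E/Z isomers. The racemic centres of the intermediates disappear on aromatisation or dehydration.

Key step: step 5

Assumption: 4-bromo-2-methoxyphenol and N,2-dimethoxy-N-methylacetamide are taken as commercial materials; making the ketone from them avoids any electrophilic α-functionalisation next to the prenyl double bond. Ring A atoms are named with flavone numbering throughout.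

**Route**

Step 1
Reactants: 1 4-hydroxy-6-methyl-2H-pyran-2-one (triacetic acid lactone)
Product: 2 4-(methoxymethoxy)-6-methyl-2H-pyran-2-one
Conditions: MOMCl, i-Pr2NEt, CH2Cl2, 0 °C → rt
Reagents that add atoms: chloromethyl methyl ether, COCCl
Why: The 4-hydroxyl is a vinylogous carboxylic acid, so its ammonium salt should be O-alkylated by the hard chloromethyl ether (Williamson-type MOM protection) without touching the lactone or the methyl group.

Step 2
Reactants: 2 4-(methoxymethoxy)-6-methyl-2H-pyran-2-one; 3 dimethyl carbonate
Product: 5 methyl 2-[4-(methoxymethoxy)-2-oxo-2H-pyran-6-yl]acetate, via lithiomethyl pyrone 4 (not isolated)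
Conditions: LiN(i-Pr)2 (2.2 equiv), THF, −78 °C; then (MeO)2CO, −78 → −20 °C; aq. NH4Cl
Reagents that add atoms: none
Why: Lateral (vinylogous) deprotonation of the 6-methyl group of 4-alkoxy-6-methyl-2-pyrones by lithium diisopropylamide is established, and the extended enolate should be C-acylated by the carbonate (Claisen-type methoxycarbonylation) while the second equivalent of base stores the more acidic product as its enolate and so prevents double acylation.

Step 3
Reactants: 5 methyl 2-[4-(methoxymethoxy)-2-oxo-2H-pyran-6-yl]acetate
Product: 6 methyl 2-diazo-2-[4-(methoxymethoxy)-2-oxo-2H-pyran-6-yl]acetate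
Conditions: 4-acetamidobenzenesulfonyl azide, DBU, MeCN, 0 °C → rt
Reagents that add atoms: 4-acetamidobenzenesulfonyl azide, CC(=O)Nc1ccc(cc1)S(=O)(=O)N=[N+]=[N-]
Why: Regitz diazo transfer to a methylene group that is activated by the ester and by the electron-poor pyrone carbon, as is routine for aryl acetates.

Step 4
Reactants: 6 methyl 2-diazo-2-[4-(methoxymethoxy)-2-oxo-2H-pyran-6-yl]acetate
Product: 7 methyl 2-methoxy-2-[4-(methoxymethoxy)-2-oxo-2H-pyran-6-yl]acetate (racemic)
Conditions: Rh2(OAc)4 (1 mol %), MeOH (10 equiv), CH2Cl2, rt
Reagents that add atoms: methanol, CO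
Why: Dirhodium tetraacetate should turn the diazo ester into a rhodium carbenoid that inserts into the O–H bond of methanol (carbenoid O–H insertion), which places the future C8 methoxy group; the new stereocenter forms as a racemate and is lost when ring A aromatises.

Step 5
Reactants: 7 methyl 2-methoxy-2-[4-(methoxymethoxy)-2-oxo-2H-pyran-6-yl]acetate (racemic)
Product: 9 methyl 2,4-dihydroxy-3-methoxy-6-(methoxymethoxy)benzoate, via open-chain keto diester 8 (not isolated)
Conditions: Mg(OMe)2 (4 equiv), MeOH, reflux; aq. NH4Cl (pH 5–6)
Reagents that add atoms: magnesium methoxide, CO[Mg]OC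
Why: Methoxide adds to the lactone carbonyl and opens the 2-pyrone to the magnesium-chelated keto diester 8, in which the former pyrone C3 is the α-carbon of a 3-alkoxyglutaconate; γ-deprotonation gives a dienolate whose α-carbon (the future C4a) attacks the side-chain ester carbonyl (the future C8a) and expels methoxide, and enolisation towards C8a and C7 then gives the arene. The closest known reaction type is the magnesium methoxide ring transformation of 4-methoxy-2-pyrones with a 6-(alkoxycarbonylmethyl) or 6-(2-oxoalkyl) group into phloroglucinol carboxylates and acylphloroglucinols, a laboratory copy of the polyketide Claisen cyclisation. Ring A closes in a 6-(enolexo)-exo-trig Dieckmann-type mode and no stereocenter is formed, since the racemic methoxy-bearing carbon becomes the sp2 carbon C8. The step needs C4a-to-C8a closure rather than attack of the methoxy-bearing carbon on the former lactone ester, and it needs a lasting difference between the two oxygens ortho to C4a. The first is secured because the alternative closure would give a quaternary carbon that cannot aromatise and therefore reverts by retro-Claisen, while the wanted closure is pulled forward by aromatisation and by the magnesium phenoxide chelate; the second because the C5 oxygen is the pyrone enol ether oxygen and stays a MOM ether, whereas the C8a oxygen comes from the ester carbonyl and appears as a free phenol next to the C8 methoxy group. The MOM acetal is base-stable once it sits on the arene, and the enolate character of the open-chain species should hold back methoxide exchange at the enol ether carbon.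

Step 6
Reactants: 9 methyl 2,4-dihydroxy-3-methoxy-6-(methoxymethoxy)benzoate
Product: 10 methyl 2,4-bis[(tert-butyldimethylsilyl)oxy]-3-methoxy-6-(methoxymethoxy)benzoate
Conditions: TBSCl (3 equiv), imidazole, DMAP (cat.), DMF, 45 °C
Reagents that add atoms: tert-butyldimethylsilyl chloride, CC(C)(C)[Si](C)(C)Cl
Why: Silylation of both phenols (the free C7 hydroxyl quickly, the hydrogen-bonded C8a hydroxyl more slowly, hence excess reagent and warming) removes the acidic protons that would quench the enolate and deactivate the ester in step 9, and the silyl ethers can later be taken off with fluoride while the C5 MOM acetal stays.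

Step 7
Reactants: 11 4-bromo-2-methoxyphenol; 12 1-bromo-3-methylbut-2-ene (prenyl bromide)
Product: 13 4-bromo-2-methoxy-1-[(3-methylbut-2-en-1-yl)oxy]benzene
Conditions: K2CO3, acetone, reflux
Reagents that add atoms: none
Why: Williamson ether synthesis, the phenoxide displacing bromide at the primary allylic carbon (SN2) with O-alkylation favoured in acetone.

Step 8
Reactants: 13 4-bromo-2-methoxy-1-[(3-methylbut-2-en-1-yl)oxy]benzene; 14 N,2-dimethoxy-N-methylacetamide
Product: 16 2-methoxy-1-{3-methoxy-4-[(3-methylbut-2-en-1-yl)oxy]phenyl}ethan-1-one, via aryllithium 15 (not isolated)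
Conditions: n-BuLi, THF, −78 °C; then 14, −78 → 0 °C; aq. NH4Cl
Reagents that add atoms: none
Why: Bromine–lithium exchange at −78 °C is faster than any attack on the allylic ether, and the aryllithium should add only once to the Weinreb amide because the lithium chelate of the tetrahedral adduct survives until work-up (Weinreb ketone synthesis).

Step 9
Reactants: 16 2-methoxy-1-{3-methoxy-4-[(3-methylbut-2-en-1-yl)oxy]phenyl}ethan-1-one; 10 methyl 2,4-bis[(tert-butyldimethylsilyl)oxy]-3-methoxy-6-(methoxymethoxy)benzoate
Product: 18 1-[2,4-bis[(tert-butyldimethylsilyl)oxy]-3-methoxy-6-(methoxymethoxy)phenyl]-2-methoxy-3-{3-methoxy-4-[(3-methylbut-2-en-1-yl)oxy]phenyl}propane-1,3-dione (racemic), via lithium enolate 17 (not isolated)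
Conditions: 16 (1.3 equiv), LiN(SiMe3)2 (2.6 equiv), THF, −78 °C; then 10, −78 °C → rt; aq. NH4Cl
Reagents that add atoms: none
Why: Crossed Claisen condensation that joins C3 to C4, in which the chelated (Z)-lithium enolate of the α-methoxy ketone attacks the non-enolisable, phenol-free methyl ester and the excess base deprotonates the 2-methoxy-1,3-diketone to pull the equilibrium over, the acylation of ketone lithium enolates by O-silylated salicylate esters being a known entry to flavone diketones.

Step 10
Reactants: 18 1-[2,4-bis[(tert-butyldimethylsilyl)oxy]-3-methoxy-6-(methoxymethoxy)phenyl]-2-methoxy-3-{3-methoxy-4-[(3-methylbut-2-en-1-yl)oxy]phenyl}propane-1,3-dione (racemic)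
Product: 21 7-hydroxy-3,8-dimethoxy-2-{3-methoxy-4-[(3-methylbut-2-en-1-yl)oxy]phenyl}-5-(methoxymethoxy)-4H-chromen-4-one, via desilylated diketone 19 (not isolated), via cyclic hemiketal 20 (not isolated)
Conditions: Bu4NF (2.2 equiv), AcOH (2.2 equiv), THF, 0 °C → rt; then AcOH, 70 °C
Reagents that add atoms: none
Why: Fluoride removes both aryl silyl ethers, and only the C8a phenol can reach the ring B carbonyl (the C5 oxygen is still an acetal and the C7 phenol is meta to the acyl group), so 6-exo-trig hemiketal formation (O1–C2) and acetic-acid-promoted loss of water across C2–C3 (cyclodehydration of an o-hydroxyaryl 1,3-diketone) should give the 8-methoxyflavone and not its 6-methoxy isomer, acetic acid being too weak to cleave the aryl MOM acetal before the ring has closed or to harm the prenyl ether.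

Step 11
Reactants: 21 7-hydroxy-3,8-dimethoxy-2-{3-methoxy-4-[(3-methylbut-2-en-1-yl)oxy]phenyl}-5-(methoxymethoxy)-4H-chromen-4-one
Product: 22 5,7-dihydroxy-3,8-dimethoxy-2-{3-methoxy-4-[(3-methylbut-2-en-1-yl)oxy]phenyl}-4H-chromen-4-one (5,7-dihydroxy-3,8,3'-trimethoxy-4'-prenyloxyflavone)
Conditions: HCl (1 M), MeOH–THF, rt
Reagents that add atoms: none
Why: Acid-catalysed acetal methanolysis, in which the MOM group on the C5 oxygen peri to the C4 carbonyl is the most labile kind of aryl MOM ether and should leave with dilute acid at room temperature, conditions under which the prenyl aryl ether and the C3 enol ether should persist.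

**Compound list**

1 | 4-hydroxy-6-methyl-2H-pyran-2-one (triacetic acid lactone) | Cc1cc(O)cc(=O)o1 | starting material
2 | 4-(methoxymethoxy)-6-methyl-2H-pyran-2-one | COCOc1cc(C)oc(=O)c1 | intermediate
3 | dimethyl carbonate | COC(=O)OC | starting material
4 | [4-(methoxymethoxy)-2-oxo-2H-pyran-6-yl]methyllithium (not isolated) | [Li]Cc1cc(OCOC)cc(=O)o1 | intermediate
5 | methyl 2-[4-(methoxymethoxy)-2-oxo-2H-pyran-6-yl]acetate | COCOc1cc(CC(=O)OC)oc(=O)c1 | intermediate
6 | methyl 2-diazo-2-[4-(methoxymethoxy)-2-oxo-2H-pyran-6-yl]acetate | COCOc1cc(C(=[N+]=[N-])C(=O)OC)oc(=O)c1 | intermediate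
7 | methyl 2-methoxy-2-[4-(methoxymethoxy)-2-oxo-2H-pyran-6-yl]acetate (racemic) | COCOc1cc(C(OC)C(=O)OC)oc(=O)c1 | intermediate
8 | dimethyl (5E)-2-methoxy-5-(methoxymethoxy)-3-oxohept-5-enedioate (racemic, as its magnesium enolate, not isolated) | COC(=O)C(OC)C(=O)C/C(OCOC)=C\C(=O)OC | intermediate
9 | methyl 2,4-dihydroxy-3-methoxy-6-(methoxymethoxy)benzoate | COCOc1cc(O)c(OC)c(O)c1C(=O)OC | intermediate
10 | methyl 2,4-bis[(tert-butyldimethylsilyl)oxy]-3-methoxy-6-(methoxymethoxy)benzoate | COCOc1cc(O[Si](C)(C)C(C)(C)C)c(OC)c(O[Si](C)(C)C(C)(C)C)c1C(=O)OC | intermediate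
11 | 4-bromo-2-methoxyphenol | COc1cc(Br)ccc1O | starting material
12 | 1-bromo-3-methylbut-2-ene (prenyl bromide) | CC(C)=CCBr | starting material
13 | 4-bromo-2-methoxy-1-[(3-methylbut-2-en-1-yl)oxy]benzene | COc1cc(Br)ccc1OCC=C(C)C | intermediate
14 | N,2-dimethoxy-N-methylacetamide | COCC(=O)N(C)OC | starting material
15 | {3-methoxy-4-[(3-methylbut-2-en-1-yl)oxy]phenyl}lithium (not isolated) | [Li]c1ccc(OCC=C(C)C)c(OC)c1 | intermediate
16 | 2-methoxy-1-{3-methoxy-4-[(3-methylbut-2-en-1-yl)oxy]phenyl}ethan-1-one | COCC(=O)c1ccc(OCC=C(C)C)c(OC)c1 | intermediate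
17 | lithium (1Z)-2-methoxy-1-{3-methoxy-4-[(3-methylbut-2-en-1-yl)oxy]phenyl}ethen-1-olate (not isolated) | [Li]O/C(=C\OC)c1ccc(OCC=C(C)C)c(OC)c1 | intermediate
18 | 1-[2,4-bis[(tert-butyldimethylsilyl)oxy]-3-methoxy-6-(methoxymethoxy)phenyl]-2-methoxy-3-{3-methoxy-4-[(3-methylbut-2-en-1-yl)oxy]phenyl}propane-1,3-dione (racemic) | COCOc1cc(O[Si](C)(C)C(C)(C)C)c(OC)c(O[Si](C)(C)C(C)(C)C)c1C(=O)C(OC)C(=O)c1ccc(OCC=C(C)C)c(OC)c1 | intermediate
19 | 1-[2,4-dihydroxy-3-methoxy-6-(methoxymethoxy)phenyl]-2-methoxy-3-{3-methoxy-4-[(3-methylbut-2-en-1-yl)oxy]phenyl}propane-1,3-dione (racemic, not isolated) | COCOc1cc(O)c(OC)c(O)c1C(=O)C(OC)C(=O)c1ccc(OCC=C(C)C)c(OC)c1 | intermediate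
20 | 2,7-dihydroxy-3,8-dimethoxy-2-{3-methoxy-4-[(3-methylbut-2-en-1-yl)oxy]phenyl}-5-(methoxymethoxy)-2,3-dihydro-4H-chromen-4-one (racemic mixture of diastereomers, not isolated) | COCOc1cc(O)c(OC)c2OC(O)(c3ccc(OCC=C(C)C)c(OC)c3)C(OC)C(=O)c12 | intermediate
21 | 7-hydroxy-3,8-dimethoxy-2-{3-methoxy-4-[(3-methylbut-2-en-1-yl)oxy]phenyl}-5-(methoxymethoxy)-4H-chromen-4-one | COCOc1cc(O)c(OC)c2oc(-c3ccc(OCC=C(C)C)c(OC)c3)c(OC)c(=O)c12 | intermediate
22 | 5,7-dihydroxy-3,8-dimethoxy-2-{3-methoxy-4-[(3-methylbut-2-en-1-yl)oxy]phenyl}-4H-chromen-4-one | COc1cc(-c2oc3c(OC)c(O)cc(O)c3c(=O)c2OC)ccc1OCC=C(C)C | target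

**Count and risks**

Total steps: 11. Longest linear sequence: 9 steps (steps 1–6, then 9–11); the ring B ketone takes 2 steps (7 and 8).

Steps most likely to fail:

Step 9. The enolate may fail to add to the ester carbonyl, which is shielded on both sides by ortho oxygen substituents and fed by three donor oxygens; proton transfer or slow desilylation by the enolate could then take over. The fallback sets out from 10 and returns at 18, replacing the ester by an aldehyde as the electrophile. Compound 10 is reduced with i-Bu2AlH (CH2Cl2, −78 → 0 °C) to [2,4-bis[(tert-butyldimethylsilyl)oxy]-3-methoxy-6-(methoxymethoxy)phenyl]methanol F1. This is oxidised with MnO2 (CH2Cl2, rt) to 2,4-bis[(tert-butyldimethylsilyl)oxy]-3-methoxy-6-(methoxymethoxy)benzaldehyde F2. Aldol addition of enolate 17 at −78 °C, quenched cold to prevent silyl migration to the new alkoxide, should give 3-[2,4-bis[(tert-butyldimethylsilyl)oxy]-3-methoxy-6-(methoxymethoxy)phenyl]-3-hydroxy-2-methoxy-1-{3-methoxy-4-[(3-methylbut-2-en-1-yl)oxy]phenyl}propan-1-one F3 as a mixture of diastereomers. Oxidation with Dess–Martin periodinane (NaHCO3, CH2Cl2) then gives diketone 18.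

Step 5. The carbon between the ketone and the side-chain ester is the most acidic site, and its chelated magnesium enolate may shut the ester off as an electrophile so that the reaction stops at the open chain. Long heating in methanol may also exchange the methoxymethyl enol ether for a methyl enol ether by addition–elimination before ring A has formed. The fallback sets out from 7 and returns at 9, separating ring opening from ring closure and closing without magnesium or methanol. The lactone is opened with NaOMe (1.1 equiv, MeOH–THF, 0 °C, short contact) and the keto diester 8 is isolated after a buffered quench. Its dianion is then generated with LiN(i-Pr)2 or KN(SiMe3)2 (2.5 equiv, THF, −78 → 0 °C), so that the C4a–C8a Dieckmann closure runs under kinetic, aprotic conditions and 9 forms on work-up. No compound outside the list arises on this path (F0).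

Step 2. Metalation may occur on the pyrone ring (helped by the MOM oxygen) instead of on the methyl group, the extended enolate may add to a second pyrone molecule before the sluggish carbonate captures it, or the product may be acylated twice. The fallback sets out from 1 and returns at 5, reversing the order of protection and carboxylation. Triacetic acid lactone is converted with LiN(i-Pr)2 (3.2 equiv, THF, −78 °C) into its dianion, in which the C4 oxyanion switches off ring metalation and attack on the ring. Methoxycarbonylation with 3 should give methyl 2-(4-hydroxy-2-oxo-2H-pyran-6-yl)acetate F4. O-Alkylation with MOMCl and i-Pr2NEt (CH2Cl2, 0 °C) then gives 5.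

Further compounds
F1 | step 9 | [2,4-bis[(tert-butyldimethylsilyl)oxy]-3-methoxy-6-(methoxymethoxy)phenyl]methanol | COCOc1cc(O[Si](C)(C)C(C)(C)C)c(OC)c(O[Si](C)(C)C(C)(C)C)c1CO
F2 | step 9 | 2,4-bis[(tert-butyldimethylsilyl)oxy]-3-methoxy-6-(methoxymethoxy)benzaldehyde | COCOc1cc(O[Si](C)(C)C(C)(C)C)c(OC)c(O[Si](C)(C)C(C)(C)C)c1C=O
F3 | step 9 | 3-[2,4-bis[(tert-butyldimethylsilyl)oxy]-3-methoxy-6-(methoxymethoxy)phenyl]-3-hydroxy-2-methoxy-1-{3-methoxy-4-[(3-methylbut-2-en-1-yl)oxy]phenyl}propan-1-one (mixture of diastereomers) | COCOc1cc(O[Si](C)(C)C(C)(C)C)c(OC)c(O[Si](C)(C)C(C)(C)C)c1C(O)C(OC)C(=O)c1ccc(OCC=C(C)C)c(OC)c1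
F0 | step 5 | none | none
F4 | step 2 | methyl 2-(4-hydroxy-2-oxo-2H-pyran-6-yl)acetate | COC(=O)Cc1cc(O)cc(=O)o1
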